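**Retrosynthetic overview**

1. The target 28 is released from the penta-silyl flavanone 27 by one buffered fluoride step. All five phenols travel as TBS ethers, so no acid meets the C2–O1 benzylic ether (flanked by the trioxygenated ring B) or the lavandulyl alkenes next to free phenols.
2. The strategy rests on C2: a methine bonded to O1 and to the electron-rich ring B. It is traced back to the benzylic OCH2 of an aryl benzyl ether whose hydridic C–H lies six atoms from a carbene carbon at C3. Cutting C2–C3 gives diazomethyl ketone 26; ring C is the only ring made (rings A and B are bought as arenes) and closes by rhodium carbenoid C–H insertion.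
3. 26 comes from acid 22 and aldehyde 21. The O1–CH2 bond is made by Mitsunobu etherification of salicylaldehyde 17 with the ring B benzyl alcohol 20 (from 2,4,6-trihydroxybenzaldehyde).
4. 17 comes from phenol 16 by ortho-formylation; both ortho sites are equivalent, which fixes the 6-lavandulyl pattern. 16 comes from 2-iodoresorcinol by silylation, C–H borylation para to iodine, Negishi coupling at C–I and C–B oxidation.
5. The side chain enters as (S)-lavandulyl iodide 9, made by Evans deconjugative alkylation of a senecioyl imide with prenyl bromide; this sets the side-chain stereocentre (R in the target).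

Key step: step 15

Abbreviations: TBS = tert-butyldimethylsilyl, TBSO = tert-butyldimethylsilyloxy, lavandulyl = 5-methyl-2-(prop-1-en-2-yl)hex-4-en-1-yl, B2pin2 = bis(pinacolato)diboron, SPhos = 2-dicyclohexylphosphino-2',6'-dimethoxybiphenyl, DIAD = diisopropyl azodicarboxylate.

Assumption: the sense of induction of Rh2(PTTL)4 in this 1,6-insertion cannot be predicted with certainty; the enantiomer of the catalyst is chosen once a model benzyl ether shows which is the one leading to (2S).

**Route**

Step 1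
Reactants: 1 (S)-4-benzyloxazolidin-2-one; 2 3-methylbut-2-enoyl chloride
Product: 4 (S)-4-benzyl-3-(3-methylbut-2-enoyl)oxazolidin-2-one, via lithium oxazolidinide 3 (not isolated)
Conditions: n-BuLi (1.05 equiv), THF, −78 °C; then 2, −78 → 0 °C
Reagents that add atoms: none
Why: N-acylation of the lithiated Evans auxiliary by the acid chloride, run without amine base so that no vinylketene is formed from the senecioyl chloride.

Step 2
Reactants: 4 (S)-4-benzyl-3-(3-methylbut-2-enoyl)oxazolidin-2-one; 5 1-bromo-3-methylbut-2-ene (prenyl bromide)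
Product: 7 (S)-4-benzyl-3-[(2S)-5-methyl-2-(prop-1-en-2-yl)hex-4-enoyl]oxazolidin-2-one, via sodium dienolate 6 (not isolated)
Conditions: NaN(SiMe3)2 (1.1 equiv), THF, −78 °C; then 5 (3 equiv), −78 → −40 °C
Reagents that add atoms: none
Why: Evans deconjugative alkylation, in which γ-deprotonation of the s-cis enoyl imide gives the sodium-chelated (Z)-dienolate and prenyl bromide attacks its α-carbon on the face away from the benzyl group, which should set the (2S) centre of the lavandulyl skeleton.

Step 3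
Reactants: 7 (S)-4-benzyl-3-[(2S)-5-methyl-2-(prop-1-en-2-yl)hex-4-enoyl]oxazolidin-2-one
Product: 8 (S)-lavandulol [(2S)-5-methyl-2-(prop-1-en-2-yl)hex-4-en-1-ol]
Conditions: LiBH4 (1.5 equiv), MeOH (1.5 equiv), Et2O, 0 °C
Reagents that add atoms: none
Why: reductive cleavage of the exocyclic imide carbonyl by LiBH4 releases the primary alcohol and the auxiliary under conditions too mild to epimerise or conjugate the α-allylic stereocentre.

Step 4
Reactants: 8 (S)-lavandulol
Product: 9 (S)-lavandulyl iodide [(3S)-3-(iodomethyl)-2,6-dimethylhepta-1,5-diene]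
Conditions: I2, PPh3, imidazole, CH2Cl2, 0 °C → rt
Reagents that add atoms: iodine, II
Why: Appel-type iodination of a primary alcohol by SN2 displacement of the oxyphosphonium at CH2, leaving the β-stereocentre untouched.

Step 5
Reactants: 10 2-iodobenzene-1,3-diol (2-iodoresorcinol)
Product: 11 2-iodo-1,3-bis(TBSO)benzene
Conditions: TBSCl (2.4 equiv), imidazole (5 equiv), DMF, rt
Reagents that add atoms: tert-butyldimethylsilyl chloride, CC(C)(C)[Si](C)(C)Cl
Why: standard imidazole-mediated silylation of both phenols, which installs the future C5 and C7 silyl ethers on either side of the iodide.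

Step 6
Reactants: 11 2-iodo-1,3-bis(TBSO)benzene
Product: 12 2-[3,5-bis(TBSO)-4-iodophenyl]-4,4,5,5-tetramethyl-1,3,2-dioxaborolane
Conditions: [Ir(OMe)(cod)]2 (1.5 mol %), 4,4'-di-tert-butyl-2,2'-bipyridine (3 mol %), B2pin2 (1.0 equiv), hexane, 60 °C
Reagents that add atoms: bis(pinacolato)diboron, CC1(C)OB(OC1(C)C)B1OC(C)(C)C(C)(C)O1
Why: sterically controlled iridium-catalysed aromatic C–H borylation, which should go only to the one C–H that has no ortho substituent (para to iodine) and so marks the future O1 carbon without ambiguity, the aryl iodide being tolerated.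

Step 7
Reactants: 9 (S)-lavandulyl iodide; 12 2-[3,5-bis(TBSO)-4-iodophenyl]-4,4,5,5-tetramethyl-1,3,2-dioxaborolane
Product: 15 2-{3,5-bis(TBSO)-4-[(2R)-lavandulyl]phenyl}-4,4,5,5-tetramethyl-1,3,2-dioxaborolane, via (S)-lavandulyllithium 13 (not isolated), via (S)-lavandulylzinc chloride 14 (not isolated)
Conditions: 9 (1.3 equiv), t-BuLi (2.6 equiv), Et2O–pentane, −78 °C; ZnCl2 (1.4 equiv, THF), −78 °C → rt; then 12, Pd(OAc)2 (3 mol %), SPhos (6 mol %), THF, 45 °C
Reagents that add atoms: none
Why: Negishi sp3–sp2 coupling, in which iodine–lithium exchange and transmetalation give the primary alkylzinc without radical intermediates (no vinyl shift, β-stereocentre untouched), the bulky biarylphosphine favours reductive elimination over β-hydride elimination at the doubly ortho-substituted aryl, and the pinacol boronate stays inert because no base is present.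

Step 8
Reactants: 15 2-{3,5-bis(TBSO)-4-[(2R)-lavandulyl]phenyl}-4,4,5,5-tetramethyl-1,3,2-dioxaborolane
Product: 16 3,5-bis(TBSO)-4-[(2R)-lavandulyl]phenol
Conditions: NaBO3·4H2O (3 equiv), THF/H2O (1:1), 0 °C → rt
Reagents that add atoms: sodium perborate, [Na+].[Na+].O[B-]1(O)OO[B-](O)(O)OO1
Why: perborate oxidation of the arylboronate (peroxide addition to boron, then 1,2-aryl shift to oxygen) gives the phenol, and this nucleophilic oxidant should leave the two alkenes and the hindered aryl silyl ethers alone.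

Step 9
Reactants: 16 3,5-bis(TBSO)-4-[(2R)-lavandulyl]phenol
Product: 17 2,4-bis(TBSO)-6-hydroxy-3-[(2R)-lavandulyl]benzaldehyde
Conditions: MgCl2 (2.5 equiv), Et3N (4 equiv), (CH2O)n (6 equiv), THF, 65 °C
Reagents that add atoms: paraformaldehyde (formaldehyde unit), C=O
Why: magnesium phenoxide-directed ortho-formylation (Casnati–Skattebøl) places the formyl group next to the free hydroxyl, and since the two ortho positions are equivalent only one regioisomer can form, with the carbonyl carbon between the future O1 and the C5 silyl ether.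

Step 10
Reactants: 18 2,4,6-trihydroxybenzaldehyde
Product: 19 2,4,6-tris(TBSO)benzaldehyde
Conditions: TBSCl (3.6 equiv), imidazole (7 equiv), DMAP (cat.), DMF, rt → 40 °C
Reagents that add atoms: tert-butyldimethylsilyl chloride, CC(C)(C)[Si](C)(C)Cl
Why: exhaustive silylation of the three phenols, DMAP and gentle warming being used to overcome the hydrogen bonds of the two ortho hydroxyls to the aldehyde.

Step 11
Reactants: 19 2,4,6-tris(TBSO)benzaldehyde
Product: 20 [2,4,6-tris(TBSO)phenyl]methanol
Conditions: i-Bu2AlH (1.2 equiv), CH2Cl2, −78 °C; aq. potassium sodium tartrate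
Reagents that add atoms: none
Why: hydride reduction of the aldehyde at low temperature gives an aluminium alkoxide that should not trigger aryl-to-alkyl silyl migration; the ionisation-prone alcohol is to be purified on base-washed silica and used at once.

Step 12
Reactants: 17 2,4-bis(TBSO)-6-hydroxy-3-[(2R)-lavandulyl]benzaldehyde; 20 [2,4,6-tris(TBSO)phenyl]methanol
Product: 21 2,4-bis(TBSO)-3-[(2R)-lavandulyl]-6-{[2,4,6-tris(TBSO)phenyl]methoxy}benzaldehyde
Conditions: PPh3 (1.5 equiv), DIAD (1.5 equiv), toluene, 0 °C → rt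
Reagents that add atoms: none
Why: Mitsunobu etherification, in which the acidic hydrogen-bonded salicylaldehyde phenol is O-alkylated by the oxyphosphonium salt of the primary benzylic alcohol under neutral conditions, avoiding the unstable trioxygenated benzyl halide.

Step 13
Reactants: 21 2,4-bis(TBSO)-3-[(2R)-lavandulyl]-6-{[2,4,6-tris(TBSO)phenyl]methoxy}benzaldehyde
Product: 22 2,4-bis(TBSO)-3-[(2R)-lavandulyl]-6-{[2,4,6-tris(TBSO)phenyl]methoxy}benzoic acid
Conditions: NaClO2 (3 equiv), NaH2PO4 (3 equiv), 2-methyl-2-butene (30 equiv), t-BuOH/THF/H2O, 0 °C → rt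
Reagents that add atoms: sodium chlorite, [Na+].[O-]Cl=O
Why: Pinnick oxidation of the hindered aryl aldehyde, with a large excess of 2-methyl-2-butene to intercept hypochlorous acid before it reaches the lavandulyl alkenes or the electron-rich rings.

Step 14
Reactants: 22 2,4-bis(TBSO)-3-[(2R)-lavandulyl]-6-{[2,4,6-tris(TBSO)phenyl]methoxy}benzoic acid; 23 (trimethylsilyl)diazomethane
Product: 26 2-diazo-1-{2,4-bis(TBSO)-3-[(2R)-lavandulyl]-6-{[2,4,6-tris(TBSO)phenyl]methoxy}phenyl}ethan-1-one, via acid chloride 24 (not isolated), via C-silyl diazoketone 25 (not isolated)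
Conditions: 1-chloro-N,N,2-trimethylprop-1-en-1-amine (1.3 equiv), CH2Cl2, 0 °C → rt; then 23 (2.5 equiv), Et3N (1.5 equiv), THF/MeCN (1:1), 0 °C → rt; aq. NaHCO3 work-up
Reagents that add atoms: none
Why: the Ghosez reagent makes the acid chloride without releasing HCl (which would cleave the acid-labile benzyl ether), C-acylation of the diazoalkane follows as in the first stage of an Arndt–Eistert sequence, and the C–Si bond is hydrolysed on work-up.

Step 15
Reactants: 26 2-diazo-1-{2,4-bis(TBSO)-3-[(2R)-lavandulyl]-6-{[2,4,6-tris(TBSO)phenyl]methoxy}phenyl}ethan-1-one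
Product: 27 (2S)-5,7-bis(TBSO)-6-[(2R)-lavandulyl]-2-[2,4,6-tris(TBSO)phenyl]chroman-4-one
Conditions: Rh2(PTTL)4 [dirhodium tetrakis(N-phthaloyl-tert-leucinate)] (2 mol %, as the single enantiomer leading to 27), CH2Cl2, 0 °C, slow addition of 26 (final 0.01 M)
Reagents that add atoms: none
Why: The dimer of divalent rhodium expels N2 from 26 to give an electrophilic metal carbene at C3, which inserts into one of the two benzylic C–H bonds of the O1–CH2–aryl unit through a concerted, asynchronous three-centre transition state with hydride-transfer character, forming C2–C3 with retention at carbon. The closest known reaction type is the chiral dirhodium carboxylate-catalysed intramolecular C–H insertion of 2-alkoxyaryl diazoketones to chroman-4-ones, together with the related insertions into benzylic ether C–H bonds that give 2-aryl-2,3-dihydrobenzofurans. Ring C closes by a 1,6-insertion (six-membered array C3–C4–C4a–C8a–O1–C2); this is the only activated C–H within reach, because the silyl ethers carry no C–H next to oxygen and the lavandulyl alkenes sit meta to the carbene-bearing carbon and cannot reach it. The C2 configuration is catalyst-controlled: the phthalimido walls of the tert-leucinate ligands should tell the two benzylic hydrogens apart, the remote side-chain centre having no influence. The step needs chemoselectivity for C–H insertion over oxonium ylide formation at O1 with 1,2-benzyl shift (which would lead to a 2-benzylbenzofuran-3-one) and over attack on the C5 silyl ether oxygen; this should be helped by the low basicity of O1 (a vinylogous ester oxygen flanked by a 2,6-disubstituted benzyl group), by the strongly hydridic C–H (next to oxygen and benzylic to a trioxygenated ring), by the bulky carboxylate ligands and by slow addition in a non-coordinating solvent. Ring C forms under neutral conditions, so no retro-oxa-Michael opening to the chalcone can erode C2.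

Step 16
Reactants: 27 (2S)-5,7-bis(TBSO)-6-[(2R)-lavandulyl]-2-[2,4,6-tris(TBSO)phenyl]chroman-4-one
Product: 28 (2S)-5,7-dihydroxy-6-[(2R)-5-methyl-2-(prop-1-en-2-yl)hex-4-en-1-yl]-2-(2,4,6-trihydroxyphenyl)-2,3-dihydro-4H-chromen-4-one
Conditions: Bu4NF (6 equiv), AcOH (6 equiv), THF, 0 °C; pH 6 phosphate buffer work-up
Reagents that add atoms: none
Why: fluoride cleaves all five aryl Si–O bonds, and the acetic acid buffer keeps the freed phenols protonated so that neither phenoxide-driven opening of ring C (loss of C2 configuration) nor acid-induced cyclisation of a phenol onto the lavandulyl alkenes should occur.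

**Compound list**

1 | (S)-4-benzyloxazolidin-2-one | O=C1N[C@@H](Cc2ccccc2)CO1 | starting material
2 | 3-methylbut-2-enoyl chloride | CC(C)=CC(=O)Cl | starting material
3 | lithium (S)-4-benzyl-2-oxooxazolidin-3-ide | [Li+].O=C1[N-][C@@H](Cc2ccccc2)CO1 | intermediate (not isolated)
4 | (S)-4-benzyl-3-(3-methylbut-2-enoyl)oxazolidin-2-one | CC(C)=CC(=O)N1[C@@H](Cc2ccccc2)COC1=O | intermediate
5 | 1-bromo-3-methylbut-2-ene (prenyl bromide) | CC(C)=CCBr | starting material
6 | sodium (Z)-dienolate of 4 | C=C(C)/C=C(\[O-])N1[C@@H](Cc2ccccc2)COC1=O.[Na+] | intermediate (not isolated)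
7 | (S)-4-benzyl-3-[(2S)-5-methyl-2-(prop-1-en-2-yl)hex-4-enoyl]oxazolidin-2-one | C=C(C)[C@H](CC=C(C)C)C(=O)N1[C@@H](Cc2ccccc2)COC1=O | intermediate
8 | (S)-lavandulol, (2S)-5-methyl-2-(prop-1-en-2-yl)hex-4-en-1-ol | C=C(C)[C@H](CC=C(C)C)CO | intermediate
9 | (S)-lavandulyl iodide, (3S)-3-(iodomethyl)-2,6-dimethylhepta-1,5-diene | C=C(C)[C@H](CC=C(C)C)CI | intermediate
10 | 2-iodobenzene-1,3-diol (2-iodoresorcinol) | Oc1cccc(O)c1I | starting material
11 | 2-iodo-1,3-bis(TBSO)benzene | CC(C)(C)[Si](C)(C)Oc1cccc(O[Si](C)(C)C(C)(C)C)c1I | intermediate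
12 | 2-[3,5-bis(TBSO)-4-iodophenyl]-4,4,5,5-tetramethyl-1,3,2-dioxaborolane | CC1(C)OB(OC1(C)C)c1cc(O[Si](C)(C)C(C)(C)C)c(I)c(O[Si](C)(C)C(C)(C)C)c1 | intermediate
13 | (S)-lavandulyllithium, [(2S)-5-methyl-2-(prop-1-en-2-yl)hex-4-en-1-yl]lithium | C=C(C)[C@H](CC=C(C)C)C[Li] | intermediate (not isolated)
14 | (S)-lavandulylzinc chloride, [(2S)-5-methyl-2-(prop-1-en-2-yl)hex-4-en-1-yl]zinc chloride | C=C(C)[C@H](CC=C(C)C)C[Zn]Cl | intermediate (not isolated)
15 | 2-{3,5-bis(TBSO)-4-[(2R)-lavandulyl]phenyl}-4,4,5,5-tetramethyl-1,3,2-dioxaborolane | C=C(C)[C@H](CC=C(C)C)Cc1c(O[Si](C)(C)C(C)(C)C)cc(B2OC(C)(C)C(C)(C)O2)cc1O[Si](C)(C)C(C)(C)C | intermediate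
16 | 3,5-bis(TBSO)-4-[(2R)-lavandulyl]phenol | C=C(C)[C@H](CC=C(C)C)Cc1c(O[Si](C)(C)C(C)(C)C)cc(O)cc1O[Si](C)(C)C(C)(C)C | intermediate
17 | 2,4-bis(TBSO)-6-hydroxy-3-[(2R)-lavandulyl]benzaldehyde | C=C(C)[C@H](CC=C(C)C)Cc1c(O[Si](C)(C)C(C)(C)C)cc(O)c(C=O)c1O[Si](C)(C)C(C)(C)C | intermediate
18 | 2,4,6-trihydroxybenzaldehyde | O=Cc1c(O)cc(O)cc1O | starting material
19 | 2,4,6-tris(TBSO)benzaldehyde | O=Cc1c(O[Si](C)(C)C(C)(C)C)cc(O[Si](C)(C)C(C)(C)C)cc1O[Si](C)(C)C(C)(C)C | intermediate
20 | [2,4,6-tris(TBSO)phenyl]methanol | OCc1c(O[Si](C)(C)C(C)(C)C)cc(O[Si](C)(C)C(C)(C)C)cc1O[Si](C)(C)C(C)(C)C | intermediate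
21 | 2,4-bis(TBSO)-3-[(2R)-lavandulyl]-6-{[2,4,6-tris(TBSO)phenyl]methoxy}benzaldehyde | C=C(C)[C@H](CC=C(C)C)Cc1c(O[Si](C)(C)C(C)(C)C)cc(OCc2c(O[Si](C)(C)C(C)(C)C)cc(O[Si](C)(C)C(C)(C)C)cc2O[Si](C)(C)C(C)(C)C)c(C=O)c1O[Si](C)(C)C(C)(C)C | intermediate
22 | 2,4-bis(TBSO)-3-[(2R)-lavandulyl]-6-{[2,4,6-tris(TBSO)phenyl]methoxy}benzoic acid | C=C(C)[C@H](CC=C(C)C)Cc1c(O[Si](C)(C)C(C)(C)C)cc(OCc2c(O[Si](C)(C)C(C)(C)C)cc(O[Si](C)(C)C(C)(C)C)cc2O[Si](C)(C)C(C)(C)C)c(C(=O)O)c1O[Si](C)(C)C(C)(C)C | intermediate
23 | (trimethylsilyl)diazomethane | C[Si](C)(C)C=[N+]=[N-] | starting material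
24 | 2,4-bis(TBSO)-3-[(2R)-lavandulyl]-6-{[2,4,6-tris(TBSO)phenyl]methoxy}benzoyl chloride | C=C(C)[C@H](CC=C(C)C)Cc1c(O[Si](C)(C)C(C)(C)C)cc(OCc2c(O[Si](C)(C)C(C)(C)C)cc(O[Si](C)(C)C(C)(C)C)cc2O[Si](C)(C)C(C)(C)C)c(C(=O)Cl)c1O[Si](C)(C)C(C)(C)C | intermediate (not isolated)
25 | 2-diazo-2-(trimethylsilyl)-1-{2,4-bis(TBSO)-3-[(2R)-lavandulyl]-6-{[2,4,6-tris(TBSO)phenyl]methoxy}phenyl}ethan-1-one | C=C(C)[C@H](CC=C(C)C)Cc1c(O[Si](C)(C)C(C)(C)C)cc(OCc2c(O[Si](C)(C)C(C)(C)C)cc(O[Si](C)(C)C(C)(C)C)cc2O[Si](C)(C)C(C)(C)C)c(C(=O)C(=[N+]=[N-])[Si](C)(C)C)c1O[Si](C)(C)C(C)(C)C | intermediate (not isolated)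
26 | 2-diazo-1-{2,4-bis(TBSO)-3-[(2R)-lavandulyl]-6-{[2,4,6-tris(TBSO)phenyl]methoxy}phenyl}ethan-1-one | C=C(C)[C@H](CC=C(C)C)Cc1c(O[Si](C)(C)C(C)(C)C)cc(OCc2c(O[Si](C)(C)C(C)(C)C)cc(O[Si](C)(C)C(C)(C)C)cc2O[Si](C)(C)C(C)(C)C)c(C(=O)C=[N+]=[N-])c1O[Si](C)(C)C(C)(C)C | intermediate
27 | (2S)-5,7-bis(TBSO)-6-[(2R)-lavandulyl]-2-[2,4,6-tris(TBSO)phenyl]chroman-4-one | C=C(C)[C@H](CC=C(C)C)Cc1c(O[Si](C)(C)C(C)(C)C)cc2c(c1O[Si](C)(C)C(C)(C)C)C(=O)C[C@@H](c1c(O[Si](C)(C)C(C)(C)C)cc(O[Si](C)(C)C(C)(C)C)cc1O[Si](C)(C)C(C)(C)C)O2 | intermediate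
28 | (2S)-5,7-dihydroxy-6-[(2R)-5-methyl-2-(prop-1-en-2-yl)hex-4-en-1-yl]-2-(2,4,6-trihydroxyphenyl)-2,3-dihydro-4H-chromen-4-one | C=C(C)[C@H](CC=C(C)C)Cc1c(O)cc2c(c1O)C(=O)C[C@@H](c1c(O)cc(O)cc1O)O2 | target

**Step count and risks**

Total step count: 16. Longest linear sequence: 12 steps (steps 1–4, 7–9 and 12–16).

Steps most likely to fail:

Step 15. The carbenoid may be diverted before it reaches the benzylic C–H: attack of O1 on the carbene gives an oxonium ylide whose very stabilised benzyl group shifts to carbon, silyl transfer from the C5 ether oxygen is a second escape, and the two benzylic hydrogens may be told apart poorly. The fallback sets out from 17 and 19 and comes back at 27. Addition of MeMgBr (excess, THF, −78 → 0 °C) to 17 should give the benzylic carbinol F1. Oxidation with MnO2 in CH2Cl2 should give the 2'-hydroxyacetophenone F2. Kabbe-type condensation of F2 with 19 (pyrrolidine, toluene, 4 Å molecular sieves, 60 °C; aldol condensation then oxa-Michael closure) should give the flavanone as a mixture of C2 epimers F3. Because the side-chain centre is fixed, the two epimers are diastereomers and should be separable by preparative HPLC on a chiral stationary phase; the (2S) epimer is 27, and the other can be re-equilibrated with the amine and recycled.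

Step 12. The oxyphosphonium salt of the trioxygenated benzyl alcohol may ionise instead of undergoing SN2 attack, leading to C-benzylation of ring A or self-condensation of the ring B unit, and the doubly ortho-substituted benzylic carbon may react slowly. The fallback sets out from 20 and 17 and comes back at 21. Alcohol 20 is converted with methyl chloroformate and pyridine (CH2Cl2, 0 °C) to the benzyl methyl carbonate F4. F4 then benzylates phenol 17 under palladium-catalysed benzylic substitution (Pd(η3-C3H5)(C5H5), DPEphos, toluene, 60 °C) through a benzylpalladium intermediate, with loss of CO2 and methanol, to give 21.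

Step 7. β-Hydride elimination from the alkylpalladium intermediate (which would give a conjugated diene), slow coupling at the doubly ortho-substituted iodide, or unwanted transmetalation of the boronate may lower the conversion. The fallback sets out from 12 and 9 and comes back at 16; it makes the C–O bond first and the C–C bond by a boron-based coupling. Oxidation of 12 with NaBO3·4H2O should give 4-iodo-3,5-bis(TBSO)phenol F5. The alkyllithium 13 (from 9 as in step 7) is added to 9-methoxy-9-borabicyclo[3.3.1]nonane to give the lithium alkyl(methoxy)borate F6. F6 is coupled with F5, present as its phenoxide, in a B-alkyl Suzuki–Miyaura reaction (PdCl2(dppf), K3PO4, DMF/THF, rt) to give 16 directly.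

**Further compounds**

F1 | step 15 | 1-{2,4-bis(TBSO)-6-hydroxy-3-[(2R)-lavandulyl]phenyl}ethan-1-ol (both carbinol epimers) | C=C(C)[C@H](CC=C(C)C)Cc1c(O[Si](C)(C)C(C)(C)C)cc(O)c(C(C)O)c1O[Si](C)(C)C(C)(C)C
F2 | step 15 | 1-{2,4-bis(TBSO)-6-hydroxy-3-[(2R)-lavandulyl]phenyl}ethan-1-one | C=C(C)[C@H](CC=C(C)C)Cc1c(O[Si](C)(C)C(C)(C)C)cc(O)c(C(C)=O)c1O[Si](C)(C)C(C)(C)C
F3 | step 15 | (2RS)-5,7-bis(TBSO)-6-[(2R)-lavandulyl]-2-[2,4,6-tris(TBSO)phenyl]chroman-4-one (mixture of C2 epimers) | C=C(C)[C@H](CC=C(C)C)Cc1c(O[Si](C)(C)C(C)(C)C)cc2c(c1O[Si](C)(C)C(C)(C)C)C(=O)CC(c1c(O[Si](C)(C)C(C)(C)C)cc(O[Si](C)(C)C(C)(C)C)cc1O[Si](C)(C)C(C)(C)C)O2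
F4 | step 12 | methyl [2,4,6-tris(TBSO)phenyl]methyl carbonate | COC(=O)OCc1c(O[Si](C)(C)C(C)(C)C)cc(O[Si](C)(C)C(C)(C)C)cc1O[Si](C)(C)C(C)(C)C
F5 | step 7 | 4-iodo-3,5-bis(TBSO)phenol | Oc1cc(O[Si](C)(C)C(C)(C)C)c(I)c(O[Si](C)(C)C(C)(C)C)c1
F6 | step 7 | lithium 9-methoxy-9-[(2S)-5-methyl-2-(prop-1-en-2-yl)hex-4-en-1-yl]-9-boratabicyclo[3.3.1]nonane | C=C(C)[C@H](CC=C(C)C)C[B-]1(OC)C2CCCC1CCC2.[Li+]
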